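The constants are invented; the result is computed.

The constants become times once you multiply them by the charged amounts, and those times are what you read this flask by.

in all of them: substrate 0.20 M; reagent 0.220 M; capture agent 0.0600 M; catalyst 14 mM
- theta: a single well-mixed tank run continuously and read at steady state, 150 min in it on average
- zeta: everything together in a closed stirred flask, run for 30 min; time 30 min
- gamma: plug flow through a tube for 30 min, no back-mixing; time 30 min
- delta: one stirred flow tank at steady state, fed with the mixture as stated, mean residence time 30 min

    substrate + catalyst → catalyst + open intermediate (k1 = 31 M⁻¹ min⁻¹)
    reagent + catalyst + open intermediate → catalyst + target (k2 = 16 M⁻² min⁻¹)
    open intermediate + capture agent → trapped intermediate (k3 = 0.18 M⁻¹ min⁻¹)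
    substrate + target ⇌ idle adduct, settled at all times (K4 = 15 M⁻¹)

- percent here means substrate units held: one idle adduct counts as two
- what is said of target includes idle adduct
- the stated concentrations are those of everything mixed, before any reaction; amounts are the same in each set-up
- in an amount of target, one idle adduct counts as one target
- run time (zeta): 30 min

- the set-up with the highest amount of open intermediate at the outlet or at the end, in percent of the substrate put in ("none" if the first two lie within 2 percentage points) (theta / zeta / gamma / delta / none)
- amount of open intermediate at the outlet or at the end, in percent of the substrate put in, theta
- amount of open intermediate at the outlet or at the end, in percent of the substrate put in, zeta
- amount of open intermediate at the outlet or at the end, in percent of the substrate put in, gamma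
- amount of open intermediate at the outlet or at the end, in percent of the substrate put in, delta

Here are the half-lives at the charged amounts, as they stand at the start in zeta, with the strength of the adduct balance below them:

- substrate opening: 1.6 min
- open intermediate lost to reagent: 14 min
- open intermediate lost to capture agent: 64 min
- equilibrium constant of the idle adduct times [substrate]: 3.0

Read the first row against the next two. Substrate opens faster than open intermediate is lost, so open intermediate builds up early and the question becomes how quickly it drains. The second row against the third shows that reagent takes it faster than capture agent does. The last row shows that idle adduct can hold substrate once target exists, a delay I leave out of this reckoning.

The two losses add as rates. One over the sum of the two pseudo-first-order loss rates, at the charged [reagent], [catalyst] and [capture agent], is 16.6 min. I call this mean life of open intermediate the drain time.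

Now count substrate as opened at once. A steady tank then holds one over (one plus residence time divided by drain time), which I call the tank rule, and a closed flask or tube holds the exponential of minus time over drain time. That gives me 35.7% for delta, 16.5% for zeta and gamma, and 9.99% for theta. So I commit to delta as highest, and I take these figures as low, since [reagent] and [capture agent] fall during a run and the drain time lengthens.

The forecast names delta, with 19% for theta, 33% for zeta, 33% for gamma and 39.8% for delta, on the ground that “back-mixing keeps some material unreacted for longer”. Each figure stands above mine.

The simulation puts delta highest, with 39.7% there, 32.5% in zeta, 32.5% in gamma and 19.0% in theta.

In delta, the [reagent] of 0.143 M, with capture agent still counted at its charge, stretches the drain time to 23.3 min, longer than at the charge, and the tank rule then gives 43.7%, while the 39.7% lies between that and 35.7%. In theta, the tank rule read backward from 19.0%, with substrate still counted as opened at once, gives a drain time of 35.2 min, twice the charged 16.6 min.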